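**Retrosynthetic overview**
- The target is epicatechin-(4β→6)-epiafzelechin-(4β→8)-epicatechin-(4β→6)-epicatechin (unit 1 to unit 4 from the top). The three interflavan bonds are cut. Units 3 and 4 come from (−)-epicatechin and unit 2 from (−)-epiafzelechin, with C8 bromides as blocking groups and two orthogonal C4 leaving groups (arylsulfanyl on unit 2, 2-ethoxyethoxy on unit 3).
- Unit 1 is built, not bought: its ring C is closed through C2–C3 from an acyclic O-aryl acyloxy-acetal carrying an ortho (Z)-enol benzoate, in a cascade that also forms the C4(unit 1)–C6(unit 2) bond.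
- Enabling feature: ring A of unit 1 is a phloroglucinol ring. O1 on C8a and the oxygens on C5 and C7 sit ortho/para to C4a, so C4 is a stabilised benzylic cation site next to the oxygenated C3. An O1=C2 oxocarbenium ion can therefore pass its charge through C3 to C4, where C6 of ring A of unit 2 (C8 brominated) bonds trans to the 3-acyloxy group.
- Order: ring C of unit 1 plus the unit 1→unit 2 bond (step 16); C4(unit 2)–C8(unit 3) by silver activation of the sulfide; C4(unit 3)–C6(unit 4) by silyl triflate activation; global hydrogenolysis of 15 benzyl ethers and 3 aryl bromides.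

Key step: step 16

Remark: (−)-epicatechin and (−)-epiafzelechin are taken as purchasable (2R,3R)-flavan-3-ols; flavan numbering (O1, C2–C4, C4a, C5–C8, C8a, primes for ring B) and the α/β convention are used throughout; the acetal carbon of 18 and 19 is racemic and is lost on ionisation.

**Step 1**
Reactants: 1 (−)-epicatechin
Product: 2 5,7,3′,4′-tetra-O-benzyl-(−)-epicatechin
Conditions: BnBr (4.4 equiv), K2CO3, DMF, 0 °C → rt
Reagents that add atoms: benzyl bromide, BrCc1ccccc1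
Why: Williamson etherification under carbonate conditions should alkylate only the four phenols and leave the less acidic 3-OH and both stereocentres untouched.

**Step 2**
Reactants: 2 5,7,3′,4′-tetra-O-benzyl-(−)-epicatechin
Product: 3 8-bromo-5,7,3′,4′-tetra-O-benzyl-(−)-epicatechin
Conditions: NBS (1.0 equiv), CH2Cl2, −78 °C → rt
Reagents that add atoms: N-bromosuccinimide, O=C1CCC(=O)N1Br
Why: electrophilic aromatic bromination should go to C8, the most nucleophilic ring-A position of 5,7-di-O-benzylflavans, which installs the C8 blocking group of unit 4.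

**Step 3**
Reactants: 2 5,7,3′,4′-tetra-O-benzyl-(−)-epicatechin
Product: 4 4β-(2-ethoxyethoxy)-5,7,3′,4′-tetra-O-benzyl-(−)-epicatechin
Conditions: DDQ (2 equiv), 2-ethoxyethanol, CH2Cl2, rt
Reagents that add atoms: 2-ethoxyethanol, CCOCCO
Why: benzylic C–H oxidation by DDQ hydride abstraction at C4 gives the ring-A-stabilised cation, which the alcohol should trap anti to the axial 3-OH, setting C4 as 4β (3,4-trans).

**Step 4**
Reactants: 5 (−)-epiafzelechin
Product: 6 5,7,4′-tri-O-benzyl-(−)-epiafzelechin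
Conditions: BnBr (3.3 equiv), K2CO3, DMF, 0 °C → rt
Reagents that add atoms: benzyl bromide, BrCc1ccccc1
Why: Williamson etherification of the three phenols only, as in step 1.

**Step 5**
Reactants: 6 5,7,4′-tri-O-benzyl-(−)-epiafzelechin
Product: 7 4β-(2-ethoxyethoxy)-5,7,4′-tri-O-benzyl-(−)-epiafzelechin
Conditions: DDQ (2 equiv), 2-ethoxyethanol, CH2Cl2, rt
Reagents that add atoms: 2-ethoxyethanol, CCOCCO
Why: DDQ benzylic oxidation at C4 with alcohol capture anti to the 3-OH (4β), as in step 3.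

**Step 6**
Reactants: 7 4β-(2-ethoxyethoxy)-5,7,4′-tri-O-benzyl-(−)-epiafzelechin
Product: 8 8-bromo-4β-(2-ethoxyethoxy)-5,7,4′-tri-O-benzyl-(−)-epiafzelechin
Conditions: NBS (1.0 equiv), CH2Cl2, −40 °C
Reagents that add atoms: N-bromosuccinimide, O=C1CCC(=O)N1Br
Why: electrophilic aromatic bromination at C8 as in step 2, so that only C6 of unit 2 stays nucleophilic.

**Step 7**
Reactants: 8 8-bromo-4β-(2-ethoxyethoxy)-5,7,4′-tri-O-benzyl-(−)-epiafzelechin
Product: 9 8-bromo-4β-(2,6-dimethylphenylsulfanyl)-5,7,4′-tri-O-benzyl-(−)-epiafzelechin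
Conditions: 2,6-Me2C6H3SH (3 equiv), BF3·OEt2 (0.5 equiv), CH2Cl2, −78 → −30 °C
Reagents that add atoms: 2,6-dimethylbenzenethiol, Cc1cccc(C)c1S
Why: Lewis-acid SN1 exchange through the flavan-4-yl cation, with the thiol entering anti to the 3-OH (4β), converts the hard-acid-labile ether into a sulfide that answers only to soft activation.

**Step 8**
Reactants: 10 2,4,6-trihydroxybenzaldehyde
Product: 11 2,4-bis(benzyloxy)-6-hydroxybenzaldehyde
Conditions: BnBr (2.1 equiv), K2CO3, DMF, rt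
Reagents that add atoms: benzyl bromide, BrCc1ccccc1
Why: Williamson etherification should stop after the 4-OH and one ortho OH, because the remaining ortho OH is chelated to the aldehyde.

**Step 9**
Reactants: 11 2,4-bis(benzyloxy)-6-hydroxybenzaldehyde
Product: 12 4,6-bis(benzyloxy)-3-bromo-2-hydroxybenzaldehyde
Conditions: NBS (1.0 equiv), MeCN, −20 °C
Reagents that add atoms: N-bromosuccinimide, O=C1CCC(=O)N1Br
Why: electrophilic aromatic bromination should prefer the position ortho to the free phenol (flanked by OH and one benzyloxy group) over the position between two benzyloxy groups, placing the future C8 bromide of unit 1.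

**Step 10**
Reactants: 12 4,6-bis(benzyloxy)-3-bromo-2-hydroxybenzaldehyde
Product: 13 4,6-bis(benzyloxy)-3-bromo-2-(triisopropylsilyloxy)benzaldehyde
Conditions: i-Pr3SiOSO2CF3, 2,6-lutidine, CH2Cl2, 0 °C → rt
Reagents that add atoms: triisopropylsilyl triflate, CC(C)[Si](C(C)C)(C(C)C)OS(=O)(=O)C(F)(F)F
Why: O-silylation with the silyl triflate masks the hindered phenol so that it cannot add to the alkyne (benzofuran formation) in the next two steps.

**Step 11**
Reactants: 13 4,6-bis(benzyloxy)-3-bromo-2-(triisopropylsilyloxy)benzaldehyde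
Product: 14 [3,5-bis(benzyloxy)-2-bromo-6-ethynylphenoxy]triisopropylsilane
Conditions: Me3SiCHN2, LiN(i-Pr)2, THF, −78 °C → rt
Reagents that add atoms: (trimethylsilyl)diazomethane, C[Si](C)(C)C=[N+]=[N-]
Why: Colvin rearrangement (addition of the lithiated diazo reagent, Peterson-type elimination, loss of N2 and 1,2-hydrogen shift) gives the terminal alkyne under conditions that spare the aryl bromide and the silyl ether.

**Step 12**
Reactants: 14 [3,5-bis(benzyloxy)-2-bromo-6-ethynylphenoxy]triisopropylsilane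
Product: 15 (Z)-2-[4,6-bis(benzyloxy)-3-bromo-2-(triisopropylsilyloxy)phenyl]ethenyl benzoate
Conditions: PhCO2H (1.2 equiv), Ru(η3-2-methylallyl)2(dppb) (3 mol%; dppb = Ph2P(CH2)4PPh2), toluene, 65 °C
Reagents that add atoms: benzoic acid, OC(=O)c1ccccc1
Why: ruthenium-vinylidene-mediated anti-Markovnikov hydro-acyloxylation of a terminal alkyne should deliver the carboxylate to the terminal carbon and give the Z enol ester, which fixes the alkene geometry needed in step 16.

**Step 13**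
Reactants: 15 (Z)-2-[4,6-bis(benzyloxy)-3-bromo-2-(triisopropylsilyloxy)phenyl]ethenyl benzoate
Product: 16 (Z)-2-[4,6-bis(benzyloxy)-3-bromo-2-hydroxyphenyl]ethenyl benzoate
Conditions: Bu4NF (1.1 equiv), AcOH (1.2 equiv), THF, 0 °C
Reagents that add atoms: none
Why: acetic-acid-buffered fluoride desilylation should free the phenol without building up phenoxide that could take over the neighbouring enol benzoate.

**Step 14**
Reactants: 17 3,4-bis(benzyloxy)benzaldehyde
Product: 18 [3,4-bis(benzyloxy)phenyl](chloro)methyl pivalate (racemic)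
Conditions: t-BuCOCl, ZnCl2 (5 mol%), CH2Cl2, 0 °C → rt, used crude
Reagents that add atoms: pivaloyl chloride, CC(C)(C)C(Cl)=O
Why: Lewis-acid-catalysed addition of an acyl chloride across the aldehyde C=O gives the α-chloroalkyl ester.

**Step 15**
Reactants: 16 (Z)-2-[4,6-bis(benzyloxy)-3-bromo-2-hydroxyphenyl]ethenyl benzoate; 18 [3,4-bis(benzyloxy)phenyl](chloro)methyl pivalate
Product: 19 {2-[(Z)-2-(benzoyloxy)ethenyl]-3,5-bis(benzyloxy)-6-bromophenoxy}[3,4-bis(benzyloxy)phenyl]methyl pivalate (racemic at the acetal carbon)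
Conditions: Cs2CO3, MeCN, 0 °C
Reagents that add atoms: none
Why: Williamson-type O-alkylation of the caesium phenoxide by the SN1-reactive α-chloro ester (acyloxyalkyl ether formation) forms the O1–C2 bond, and the bulky pivalate resists acyl transfer.

**Step 16**
Reactants: 19 {2-[(Z)-2-(benzoyloxy)ethenyl]-3,5-bis(benzyloxy)-6-bromophenoxy}[3,4-bis(benzyloxy)phenyl]methyl pivalate; 9 8-bromo-4β-(2,6-dimethylphenylsulfanyl)-5,7,4′-tri-O-benzyl-(−)-epiafzelechin
Product: 22 [3-O-benzoyl-8-bromo-5,7,3′,4′-tetra-O-benzyl-epicatechin]-(4β→6)-[8-bromo-4β-(2,6-dimethylphenylsulfanyl)-5,7,4′-tri-O-benzyl-epiafzelechin], via oxocarbenium ion 20 (not isolated), via flavan-4-yl cation 21 (not isolated)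
Conditions: 9 (2.5 equiv), chiral imidodiphosphorimidate Brønsted acid (IDPi, N-triflyl, 3,3′-diaryl-BINOL-derived, 5 mol%), 5 Å MS, CH2Cl2, −60 → −30 °C
Reagents that add atoms: none
Why: Proposed new method: the chiral acid should ionise the pivalate of 19 (the carboxylate leaves, so only the O-aryl oxocarbenium ion 20 can form, paired with the chiral anion), C3 of the ortho (Z)-enol benzoate then attacks C2 and closes ring C by the C2–C3 bond in a 6-endo-trig cation–olefin (Prins) closure through a half-chair, and the ring-A-stabilised, benzoate-bridged flavan-4-yl cation 21 is captured at C4 by C6 of 9 in a Friedel–Crafts step that releases the proton and turns the catalyst over. The closest known reaction types are the Prins cyclisation of α-acyloxy ethers, imidodiphosphorimidate-catalysed asymmetric Prins and oxa-Pictet–Spengler reactions of oxocarbenium ion pairs, and the Lewis-acid coupling of flavan-4-yl cations with 8-bromoflavan-3-ols; new are the O-aryl oxocarbenium ion, the styrenyl enol ester as the olefin and the arene termination. C2 and C3: the (E)-oxocarbenium ion places the aryl group equatorial and the Z enol ester places the benzoate axial, which should give the 2,3-cis relation, while the chiral counter-anion chooses the face of 20 and so the 2R,3R series (a wrong-face product would be a diastereomer of 22, because 9 is enantiopure, and separable). C4: the arene should enter anti to the axial, participating 3-benzoate (trans-diaxial opening), giving the 3,4-trans 4β bond. Selectivity needed: attack by C3 and not C4 of the alkene (secured by the 2,4,6-trioxygenated aryl group, which outweighs the weakly donating ester oxygen), arylation at C6 only (the C8 bromides of 9 and of unit 1 block the alternative site and the self-condensation site) and an untouched sulfide (inert to the hard Brønsted acid).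

**Step 17**
Reactants: 22 [3-O-benzoyl-8-bromo-5,7,3′,4′-tetra-O-benzyl-epicatechin]-(4β→6)-[8-bromo-4β-(2,6-dimethylphenylsulfanyl)-5,7,4′-tri-O-benzyl-epiafzelechin]
Product: 23 [8-bromo-5,7,3′,4′-tetra-O-benzyl-epicatechin]-(4β→6)-[8-bromo-4β-(2,6-dimethylphenylsulfanyl)-5,7,4′-tri-O-benzyl-epiafzelechin]
Conditions: K2CO3 (cat.), MeOH/THF, rt
Reagents that add atoms: none
Why: base-catalysed transesterification removes the benzoate as methyl benzoate while sulfide, aryl bromides and benzyl ethers are inert.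

**Step 18**
Reactants: 23 [8-bromo-5,7,3′,4′-tetra-O-benzyl-epicatechin]-(4β→6)-[8-bromo-4β-(2,6-dimethylphenylsulfanyl)-5,7,4′-tri-O-benzyl-epiafzelechin]; 4 4β-(2-ethoxyethoxy)-5,7,3′,4′-tetra-O-benzyl-(−)-epicatechin
Product: 24 [8-bromo-5,7,3′,4′-tetra-O-benzyl-epicatechin]-(4β→6)-[8-bromo-5,7,4′-tri-O-benzyl-epiafzelechin]-(4β→8)-[4β-(2-ethoxyethoxy)-5,7,3′,4′-tetra-O-benzyl-epicatechin]
Conditions: 4 (3 equiv), AgOSO2CF3 (1.5 equiv), 2,6-di-tert-butyl-4-methylpyridine (2 equiv), 4 Å MS, CH2Cl2, −40 → 0 °C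
Reagents that add atoms: none
Why: thiophilic silver activation of the C4 sulfide gives the flavan-4-yl cation of unit 2, which the free C8 of 4 should capture anti to the 3-OH (Friedel–Crafts interflavan coupling, 4β→8), while the buffered soft conditions leave the 2-ethoxyethoxy group of 4 untouched.

**Step 19**
Reactants: 24 [8-bromo-5,7,3′,4′-tetra-O-benzyl-epicatechin]-(4β→6)-[8-bromo-5,7,4′-tri-O-benzyl-epiafzelechin]-(4β→8)-[4β-(2-ethoxyethoxy)-5,7,3′,4′-tetra-O-benzyl-epicatechin]; 3 8-bromo-5,7,3′,4′-tetra-O-benzyl-(−)-epicatechin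
Product: 25 [8-bromo-5,7,3′,4′-tetra-O-benzyl-epicatechin]-(4β→6)-[8-bromo-5,7,4′-tri-O-benzyl-epiafzelechin]-(4β→8)-[5,7,3′,4′-tetra-O-benzyl-epicatechin]-(4β→6)-[8-bromo-5,7,3′,4′-tetra-O-benzyl-epicatechin]
Conditions: 3 (4 equiv), Me3SiOSO2CF3 (0.2 equiv), CH2Cl2, −78 → −40 °C
Reagents that add atoms: none
Why: the hard silyl Lewis acid ionises the 2-ethoxyethoxy group and the flavan-4-yl cation of unit 3 should be captured by C6 of 3 (its C8 is blocked) anti to the 3-OH (Friedel–Crafts interflavan coupling, 4β→6), the excess of 3 outcompeting the two free C6-type sites of 24.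

**Step 20**
Reactants: 25 the protected tetramer from step 19
Product: 26 epicatechin-(4β→6)-epiafzelechin-(4β→8)-epicatechin-(4β→6)-epicatechin (target)
Conditions: H2 (1 atm), Pd(OH)2/C, Et3N, THF/MeOH/H2O, rt
Reagents that add atoms: none
Why: catalytic hydrogenolysis should cleave the 15 benzyl ethers and reduce the 3 aryl bromides (triethylamine takes up HBr) without touching any stereocentre.

**Compound list**
1 | (−)-epicatechin | O[C@@H]1Cc2c(O)cc(O)cc2O[C@@H]1c1ccc(O)c(O)c1 | starting material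
2 | 5,7,3′,4′-tetra-O-benzyl-(−)-epicatechin | O[C@@H]1Cc2c(OCc3ccccc3)cc(OCc3ccccc3)cc2O[C@@H]1c1ccc(OCc2ccccc2)c(OCc2ccccc2)c1 | intermediate
3 | 8-bromo-5,7,3′,4′-tetra-O-benzyl-(−)-epicatechin | O[C@@H]1Cc2c(OCc3ccccc3)cc(OCc3ccccc3)c(Br)c2O[C@@H]1c1ccc(OCc2ccccc2)c(OCc2ccccc2)c1 | intermediate
4 | 4β-(2-ethoxyethoxy)-5,7,3′,4′-tetra-O-benzyl-(−)-epicatechin (2,3-cis, 3,4-trans) | CCOCCO[C@H]1c2c(OCc3ccccc3)cc(OCc3ccccc3)cc2O[C@H](c2ccc(OCc3ccccc3)c(OCc3ccccc3)c2)[C@@H]1O | intermediate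
5 | (−)-epiafzelechin | Oc1ccc([C@H]2Oc3cc(O)cc(O)c3C[C@H]2O)cc1 | starting material
6 | 5,7,4′-tri-O-benzyl-(−)-epiafzelechin | c1ccccc1COc1ccc([C@H]2Oc3cc(OCc4ccccc4)cc(OCc4ccccc4)c3C[C@H]2O)cc1 | intermediate
7 | 4β-(2-ethoxyethoxy)-5,7,4′-tri-O-benzyl-(−)-epiafzelechin | c1ccccc1COc1ccc([C@H]2Oc3cc(OCc4ccccc4)cc(OCc4ccccc4)c3[C@H](OCCOCC)[C@H]2O)cc1 | intermediate
8 | 8-bromo-4β-(2-ethoxyethoxy)-5,7,4′-tri-O-benzyl-(−)-epiafzelechin | c1ccccc1COc1ccc([C@H]2Oc3c(Br)c(OCc4ccccc4)cc(OCc4ccccc4)c3[C@H](OCCOCC)[C@H]2O)cc1 | intermediate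
9 | 8-bromo-4β-(2,6-dimethylphenylsulfanyl)-5,7,4′-tri-O-benzyl-(−)-epiafzelechin | c1ccccc1COc1ccc([C@H]2Oc3c(Br)c(OCc4ccccc4)cc(OCc4ccccc4)c3[C@H](Sc3c(C)cccc3C)[C@H]2O)cc1 | intermediate
10 | 2,4,6-trihydroxybenzaldehyde | O=Cc1c(O)cc(O)cc1O | starting material
11 | 2,4-bis(benzyloxy)-6-hydroxybenzaldehyde | O=Cc1c(O)cc(OCc2ccccc2)cc1OCc1ccccc1 | intermediate
12 | 4,6-bis(benzyloxy)-3-bromo-2-hydroxybenzaldehyde | O=Cc1c(O)c(Br)c(OCc2ccccc2)cc1OCc1ccccc1 | intermediate
13 | 4,6-bis(benzyloxy)-3-bromo-2-(triisopropylsilyloxy)benzaldehyde | O=Cc1c(O[Si](C(C)C)(C(C)C)C(C)C)c(Br)c(OCc2ccccc2)cc1OCc1ccccc1 | intermediate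
14 | [3,5-bis(benzyloxy)-2-bromo-6-ethynylphenoxy]triisopropylsilane | C#Cc1c(O[Si](C(C)C)(C(C)C)C(C)C)c(Br)c(OCc2ccccc2)cc1OCc1ccccc1 | intermediate
15 | (Z)-2-[4,6-bis(benzyloxy)-3-bromo-2-(triisopropylsilyloxy)phenyl]ethenyl benzoate | O=C(O/C=C\c1c(O[Si](C(C)C)(C(C)C)C(C)C)c(Br)c(OCc2ccccc2)cc1OCc1ccccc1)c1ccccc1 | intermediate
16 | (Z)-2-[4,6-bis(benzyloxy)-3-bromo-2-hydroxyphenyl]ethenyl benzoate | O=C(O/C=C\c1c(O)c(Br)c(OCc2ccccc2)cc1OCc1ccccc1)c1ccccc1 | intermediate
17 | 3,4-bis(benzyloxy)benzaldehyde | O=Cc1ccc(OCc2ccccc2)c(OCc2ccccc2)c1 | starting material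
18 | [3,4-bis(benzyloxy)phenyl](chloro)methyl pivalate (racemic) | CC(C)(C)C(=O)OC(Cl)c1ccc(OCc2ccccc2)c(OCc2ccccc2)c1 | intermediate
19 | {2-[(Z)-2-(benzoyloxy)ethenyl]-3,5-bis(benzyloxy)-6-bromophenoxy}[3,4-bis(benzyloxy)phenyl]methyl pivalate (racemic acetal carbon) | CC(C)(C)C(=O)OC(Oc1c(Br)c(OCc2ccccc2)cc(OCc2ccccc2)c1/C=C\OC(=O)c1ccccc1)c1ccc(OCc2ccccc2)c(OCc2ccccc2)c1 | intermediate
20 | (E)-O-aryl oxocarbenium ion from 19 (ion pair with the chiral anion) | C(=[O+]c1c(Br)c(OCc2ccccc2)cc(OCc2ccccc2)c1/C=C\OC(=O)c1ccccc1)c1ccc(OCc2ccccc2)c(OCc2ccccc2)c1 | intermediate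
21 | (2R,3R)-3-benzoyloxy-8-bromo-5,7,3′,4′-tetra-O-benzylflavan-4-yl cation (benzoate-bridged) | [CH+]1c2c(OCc3ccccc3)cc(OCc3ccccc3)c(Br)c2O[C@H](c2ccc(OCc3ccccc3)c(OCc3ccccc3)c2)[C@@H]1OC(=O)c1ccccc1 | intermediate
22 | [3-O-benzoyl-8-bromo-5,7,3′,4′-tetra-O-benzyl-epicatechin]-(4β→6)-[8-bromo-4β-(2,6-dimethylphenylsulfanyl)-5,7,4′-tri-O-benzyl-epiafzelechin] | c1ccccc1COc1ccc([C@H]2Oc3c(Br)c(OCc4ccccc4)c([C@H]4c5c(OCc6ccccc6)cc(OCc6ccccc6)c(Br)c5O[C@H](c5ccc(OCc6ccccc6)c(OCc6ccccc6)c5)[C@@H]4OC(=O)c4ccccc4)c(OCc4ccccc4)c3[C@H](Sc3c(C)cccc3C)[C@H]2O)cc1 | intermediate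
23 | [8-bromo-5,7,3′,4′-tetra-O-benzyl-epicatechin]-(4β→6)-[8-bromo-4β-(2,6-dimethylphenylsulfanyl)-5,7,4′-tri-O-benzyl-epiafzelechin] | c1ccccc1COc1ccc([C@H]2Oc3c(Br)c(OCc4ccccc4)c([C@H]4c5c(OCc6ccccc6)cc(OCc6ccccc6)c(Br)c5O[C@H](c5ccc(OCc6ccccc6)c(OCc6ccccc6)c5)[C@@H]4O)c(OCc4ccccc4)c3[C@H](Sc3c(C)cccc3C)[C@H]2O)cc1 | intermediate
24 | trimer: unit 1 (8-bromo, tetra-O-benzyl)-(4β→6)-unit 2 (8-bromo, tri-O-benzyl)-(4β→8)-unit 3 (4β-(2-ethoxyethoxy), tetra-O-benzyl) | c1ccccc1COc1ccc([C@H]2Oc3c(Br)c(OCc4ccccc4)c([C@H]4c5c(OCc6ccccc6)cc(OCc6ccccc6)c(Br)c5O[C@H](c5ccc(OCc6ccccc6)c(OCc6ccccc6)c5)[C@@H]4O)c(OCc4ccccc4)c3[C@H](c3c(OCc5ccccc5)cc(OCc5ccccc5)c4c3O[C@H](c3ccc(OCc5ccccc5)c(OCc5ccccc5)c3)[C@H](O)[C@H]4OCCOCC)[C@H]2O)cc1 | intermediate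
25 | protected tetramer (15 benzyl ethers; bromides at C8 of units 1, 2 and 4) | c1ccccc1COc1ccc([C@H]2Oc3c(Br)c(OCc4ccccc4)c([C@H]4c5c(OCc6ccccc6)cc(OCc6ccccc6)c(Br)c5O[C@H](c5ccc(OCc6ccccc6)c(OCc6ccccc6)c5)[C@@H]4O)c(OCc4ccccc4)c3[C@H](c3c(OCc5ccccc5)cc(OCc5ccccc5)c4c3O[C@H](c3ccc(OCc5ccccc5)c(OCc5ccccc5)c3)[C@H](O)[C@H]4c3c(OCc5ccccc5)c(Br)c4c(c3OCc5ccccc5)C[C@@H](O)[C@@H](c3ccc(OCc5ccccc5)c(OCc5ccccc5)c3)O4)[C@H]2O)cc1 | intermediate
26 | epicatechin-(4β→6)-epiafzelechin-(4β→8)-epicatechin-(4β→6)-epicatechin (CNP0103636.1) | Oc1ccc([C@H]2Oc3cc(O)c([C@H]4c5c(O)cc(O)cc5O[C@H](c5ccc(O)c(O)c5)[C@@H]4O)c(O)c3[C@H](c3c(O)cc(O)c4c3O[C@H](c3ccc(O)c(O)c3)[C@H](O)[C@H]4c3c(O)cc4c(c3O)C[C@@H](O)[C@@H](c3ccc(O)c(O)c3)O4)[C@H]2O)cc1 | target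

**Totals and risks**
Total step count: 20. Longest linear sequence: 12 steps (from 10 through steps 8–13 and 15–20).

Steps most likely to fail:

1. Step 16. The cascade may fail by closure through a boat-like geometry (giving the 2,3-trans ring), by attack of the alkene through C4 (five-membered ring), by poor facial control from the chiral anion, or by slow capture at the deactivated C6 of 9. The fallback uses known chemistry, sets out from 4 and 9, and takes ring C of unit 1 intact from natural epicatechin. Bromination of 4 with NBS (CH2Cl2, −40 °C) should give 8-bromo-4β-(2-ethoxyethoxy)-5,7,3′,4′-tetra-O-benzyl-(−)-epicatechin F1. BF3·OEt2 (CH2Cl2, −78 °C) should ionise only the ether of F1, because the sulfide of 9 is inert to the hard Lewis acid, and C6 of 9 captures the cation anti to the 3-OH. This gives 23 directly, where the route is rejoined at step 18.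

2. Step 15. The phenoxide may take over the neighbouring enol benzoate (acyl migration followed by benzofuran formation) or be alkylated on carbon. The fallback sets out from 14 and changes the order so that the phenoxide never meets the enol ester. Buffered Bu4NF should give 2-bromo-6-ethynyl-3,5-bis(benzyloxy)phenol F2. Alkylation with 18 (Cs2CO3, MeCN, 0 °C) should give the alkyne acetal [3,5-bis(benzyloxy)-2-bromo-6-ethynylphenoxy][3,4-bis(benzyloxy)phenyl]methyl pivalate F3. The ruthenium-catalysed addition of benzoic acid used in step 12 then gives 19, where the route is rejoined.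

3. Step 12. The hindered, electron-rich alkyne may form the vinylidene slowly, add the acid in the Markovnikov sense, or lose Z selectivity. The fallback sets out from 13 and builds the enol ester from an enolate instead. Wittig reaction with Ph3P=CHOMe should give the enol ether 4,6-bis(benzyloxy)-3-bromo-1-(2-methoxyethenyl)-2-(triisopropylsilyloxy)benzene F4. Mild acid hydrolysis should give the arylacetaldehyde [4,6-bis(benzyloxy)-3-bromo-2-(triisopropylsilyloxy)phenyl]acetaldehyde F5. O-benzoylation of its potassium enolate (KN(SiMe3)2, then PhCOCl, THF, −78 °C) should give 15 after chromatographic removal of the E isomer, where the route is rejoined.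

**Further compounds**
F1 | step 16 | 8-bromo-4β-(2-ethoxyethoxy)-5,7,3′,4′-tetra-O-benzyl-(−)-epicatechin | CCOCCO[C@H]1c2c(OCc3ccccc3)cc(OCc3ccccc3)c(Br)c2O[C@H](c2ccc(OCc3ccccc3)c(OCc3ccccc3)c2)[C@@H]1O
F2 | step 15 | 2-bromo-6-ethynyl-3,5-bis(benzyloxy)phenol | C#Cc1c(O)c(Br)c(OCc2ccccc2)cc1OCc1ccccc1
F3 | step 15 | [3,5-bis(benzyloxy)-2-bromo-6-ethynylphenoxy][3,4-bis(benzyloxy)phenyl]methyl pivalate (racemic) | CC(C)(C)C(=O)OC(Oc1c(Br)c(OCc2ccccc2)cc(OCc2ccccc2)c1C#C)c1ccc(OCc2ccccc2)c(OCc2ccccc2)c1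
F4 | step 12 | 4,6-bis(benzyloxy)-3-bromo-1-(2-methoxyethenyl)-2-(triisopropylsilyloxy)benzene (E/Z mixture) | COC=Cc1c(O[Si](C(C)C)(C(C)C)C(C)C)c(Br)c(OCc2ccccc2)cc1OCc1ccccc1
F5 | step 12 | [4,6-bis(benzyloxy)-3-bromo-2-(triisopropylsilyloxy)phenyl]acetaldehyde | O=CCc1c(O[Si](C(C)C)(C(C)C)C(C)C)c(Br)c(OCc2ccccc2)cc1OCc1ccccc1
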